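# Synthesis plan for CNP0116395.1: cuprate addition and enolate alkylation on an enone ester

## The problem

CNP0116395.1 is a bicyclo[9.3.1]pentadecadiene carboxylic acid. Labels used throughout: C1 is the carboxyl-bearing quaternary carbon; C2–C12 are the other atoms of the twelve-membered ring (Z alkenes C4=C5 and C8=C9, methyl groups on C5 and C9); C13 is the spiro-epoxide carbon on C12; C14 and C15 lead back to C2; C16 begins the 4-methylpent-3-enyl chain on C1. The cyclohexane is therefore C1–C2–C15–C14–C13–C12, and the nine-carbon chain C3–C11 bridges C2 and C12 from opposite faces of it.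

Four contiguous stereocentres lie on the six-membered ring (1S, 2R, 12R, 13S with these labels): the carboxyl is cis to C3, the side chain is cis to C11, and the epoxide oxygen is cis to C11. Only C2 needs an outside source of chirality. A substituent on C2 can send a nucleophile to the far face of C1; the ester on quaternary C1 (axial when the two alkyl groups are equatorial) can send an electrophile to the far face of C12; the C12 and C1 chains then leave one face of a C13 carbonyl open.

The molecule is fragile in four ways:
- The 1,1-disubstituted epoxide next to a carboxylic acid will not survive acid, thiolate or hydride.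
- The three trisubstituted alkenes, two of them Z, exclude strong protic acid, equilibrating π-allyl intermediates and unselective electrophilic oxidants.
- The neopentyl carboxyl cannot be unmasked by saponification.
- C12 can epimerise whenever C13 is a ketone, and the epimer needed is the axial, kinetically formed one.

The feature that opens the structure is the oxidation level of C13. As a ketone it makes C12 its α-carbon and C1 its β-carbon, so a C12=C1 enone that already carries the C1 ester can take the side chain at C1 and the C11 arm at C12 in one operation. The macrocycle can then be closed at C6–C7, a bond between two primary allylic carbons remote from every stereocentre, and the ketone is converted into the epoxide at the very end.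

## Retrosynthesis

**Epoxide (29 ⇒ 28).** The C13–CH2 and C13–O bonds of the oxirane are cut back to the C13 ketone of keto acid 28 and a sulfur ylide. The neighbouring option, epoxidising a C13 exocyclic methylene, fails on chemoselectivity, since any electrophilic oxidant would take the three trisubstituted alkenes first. 28 has one stereocentre fewer and lacks the most sensitive group. The forward step must deliver CH2 to the face of C13 anti to the C12–C11 bond, and must run on the carboxylate, because the acid has to be free before an epoxide exists.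

**Unmasking (28 ⇒ 27 ⇒ 26 ⇒ 25).** No skeletal bond is cut. The order is dictated by the functional groups:
- The neopentyl methyl ester of 25 can only be cleaved by SN2 attack of thiolate at the O-methyl group. This is done while C13 is a ketal and long before the epoxide.
- The C7 sulfone of 26 is removed by palladium-catalysed hydride transfer. The carboxylate is inert to the hydride, whereas an ester might not be.
- The ketal of 27 is hydrolysed last, under mild acid, so that the C12 ketone epimer is exposed as briefly as possible.

**Macrocycle (25 ⇒ 24).** The C6–C7 bond is cut to the α-carbanion of the C7 allylic sulfone and the C6 allylic bromide of the monocyclic compound 24.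
- Closure at C2–C3 or C11–C12 would create ring stereocentres during macrocyclisation.
- Closure by olefination at C4=C5 or C8=C9 would have to create a Z-trisubstituted alkene inside a twelve-membered ring.
- The C6–C7 cut leaves both Z alkenes as spectators and reduces the bicycle to a cyclohexane with two arms.
- The forward step needs high dilution, α-alkylation of the allyl sulfone anion, and retention of both alkene geometries.

**Arm adjustment (24 ⇒ 23 ⇒ 22 ⇒ 21 ⇒ 20).** Only functional groups change. The two chain ends are different from the start: C7 is a chloride and C6 is a silyl ether. The chloride becomes the sulfone in one step without any protecting-group step at C7. The ketone is ketalised before any base is used. The silyl ether is converted to the bromide only just before ring closure.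

**Key disconnection (20 ⇒ 11 + 16 + 15).** The C1–C16 and C12–C11 bonds are cut together: the side chain returns to the Grignard reagent from bromide 16, the C11 arm to triflate 15, and the ring to enone ester 11.
- Against cutting only one bond: a single conjugate addition would leave the C12 enolate unused and C12 would have to be functionalised later, against the regiochemical preference of the ketone.
- Simplification: 11 has one stereocentre instead of three and no quaternary carbon.
- Demands: addition β to the ketone at the fully substituted C1, anti to the C2 arm; alkylation at C12 anti to the axial ester; chemoselection of the triflate over the allylic chloride.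
- The PMB ether analogue of 15 was rejected because a Z-5-alkoxy triflate is set up to cyclise to a dihydropyran. The chloride cannot do this and is itself the precursor of the sulfone.

**Carboxyl carbon (11 ⇒ 10 ⇒ 8).** The C1–CO2Me bond is cut to enone 8 and a tris(methylsulfanyl)methyl anion, which adds in a conjugate manner; the enone is restored by dehydrogenation of the resulting enolate. The shorter-looking neighbour is alkylation of 3-ethoxycyclohex-2-enone followed by 1,2-addition and transposition. That route would need an enantioselective alkylation of a vinylogous ester enolate with a functionalised allylic bromide, for which there is no dependable method. It would also need a differentiated (Z)-2-methylbut-2-ene-1,4-diol. Here C2 is set catalytically before the ring exists.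

**Ring and C2 (8 ⇒ 7 ⇒ 5 + 6).** The C12=C1 bond (aldol condensation) and the C2–C15 bond (Michael addition) are cut to aldehyde 5 and but-3-en-2-one 6. The enamine-catalysed Michael addition of aldehydes to this ketone is a reliable way to a 4-substituted cyclohexenone and sets C2. The forward steps must not erode the α-stereocentre of 7 before it becomes the γ-carbon of 8.

**Arm alkene (5 ⇒ 4 ⇒ 1 + 2).** The C4=C5 alkene is cut to silyloxy ketone 1 and the ylide from phosphonium salt 2. Unstabilised ylides add to α-alkoxy ketones with the chain cis to the oxygenated carbon, which is the Z geometry needed. This replaces any differentiation of a symmetrical-looking butenediol.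

**Triflate (15 ⇒ 14 ⇒ 13 ⇒ 12).** No carbon–carbon bond is cut. The ring of lactone 12 holds the C8=C9 geometry, and reduction gives the Z diol 13. The allylic hydroxyl is exchanged for chloride chemoselectively, and the remaining primary alcohol is triflated. 16 is purchased.

## Roads not taken

**Alternative 1: enzymatic bicyclisation.**
- Cut: C2–C3 and C1–C12 together, back to the acyclic (2Z,6Z)-geranylfarnesyl diphosphate A1.
- Forward step: a class 1 terpene synthase ionises the diphosphate, C2 attacks C3 to close the fourteen-membered ring, the C1 cation is taken by C12 to close the cyclohexane, and loss of a methyl proton gives hydrocarbon A2 with a C1 methyl group and a C13 exocyclic methylene.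
- Merits: both rings and the three stereocentres C1, C2 and C12 are formed in one step from an achiral chain. If a suitable enzyme were available, this road would be far shorter than the chosen one.
- Weak points: it needs an enzyme that accepts and folds the 2Z,6Z substrate. A1 itself requires a stereocontrolled C25 synthesis. A2 carries no oxygen: the C1 methyl must be oxidised to a carboxylic acid, which is beyond chemical reagents and needs a second, specific oxygenase. The exocyclic alkene must then be epoxidised in preference to three more electron-rich alkenes.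
- Comparison: the chosen plan is much longer. In return, it carries the carboxyl carbon and the C13 oxygen from the start and uses only reactions that can be run and corrected in an ordinary laboratory.

**Alternative 2: allyl sulfone macroalkylation as the strategic step.**
- Cut: C6–C7.
- Forward step: a strong amide base at high dilution deprotonates the C7 allylic phenyl sulfone, and the carbanion displaces the C6 allylic bromide to give ketal ester A3 (both C7 epimers).
- Merits: the ring closes between two unhindered primary allylic carbons, remote from every stereocentre, with both Z alkenes untouched. In this respect it is as good as anything available, and the chosen route uses exactly this closure in step 15 (A3 is the same compound as 25).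
- Weak points: as a plan on its own it leaves the hard part open, namely how a cyclohexane with the contiguous C2, C1 (quaternary) and C12 centres and two differentiated arms is to be made.
- Comparison: the two are complementary, not rivals. The three-component step supplies the open-chain precursor in one operation, and the chosen plan has to set against this road only that its decisive risk sits earlier, at the hindered enolate alkylation.

**Alternative 3: carbonyl-ene closure of the cyclohexane.**
- Cut: C14–C15. The substrate is macrocyclic aldehyde A4 (C15 aldehyde on C2, isopropenyl group on C12).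
- Forward step: an aluminium Lewis acid activates the aldehyde, the terminal CH2 of the isopropenyl group attacks C15 with hydrogen transfer from its methyl group, and homoallylic alcohol A5 results, with a C13 exocyclic methylene and a C15 hydroxyl.
- Merits: the ene step is mild and atom-economical, and six-membered ring formation of this kind is usually efficient. For the ring-forming event itself this road is likely to be better.
- Weak points:
  - A4 must already hold C1, C2 and C12 correctly on a flexible twelve-membered ring, where no cyclic control element exists.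
  - The aldehyde can also engage the nearer C4=C5 alkene.
  - The C15 hydroxyl must be removed afterwards.
  - C13 arrives as an alkene, so the epoxide would again have to be made by an oxidant that prefers the least electron-rich of four alkenes.
- Comparison: the chosen plan builds the stereotriad on the rigid six-membered ring and keeps C13 as a ketone, which a sulfur ylide converts to the epoxide without touching any alkene. It pays for this with a macrocyclisation that the ene route would not need at that stage.

Key step: step 10

Remark: the labels C1–C16 used for compounds 25–29 are those defined in the first section, not von Baeyer locants; the descriptors quoted with them were assigned on that basis.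
Remark: both C7 epimers of 25 and 26 are carried on together, because C7 becomes a methylene group in step 17.

## Route

Step 1
Reactants: 1 1-(tert-butyldimethylsilyloxy)propan-2-one; 2 (4-ethoxy-4-oxobutyl)triphenylphosphonium bromide
Product: 4 ethyl (4Z)-6-(tert-butyldimethylsilyloxy)-5-methylhex-4-enoate, via phosphorus ylide 3 (not isolated)
Conditions: 2, KN(SiMe3)2, THF, −78 → 0 °C; then 1, −78 °C → rt
Reagents that add atoms: none
Why: Wittig olefination; unstabilised ylides add to α-alkoxy and α-silyloxy ketones under salt-free conditions with the new chain cis to the oxygenated carbon, which is the Z geometry of C4=C5; the minor E isomer is removed by chromatography.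

Step 2
Reactants: 4 ethyl (4Z)-6-(tert-butyldimethylsilyloxy)-5-methylhex-4-enoate
Product: 5 (4Z)-6-(tert-butyldimethylsilyloxy)-5-methylhex-4-enal
Conditions: i-Bu2AlH (1.1 equiv), CH2Cl2, −78 °C; KNaC4H4O6 (aq)
Reagents that add atoms: none
Why: Partial reduction of an ester by i-Bu2AlH at low temperature; the tetrahedral aluminium hemiacetal survives until work-up, so the aldehyde is released only then.

Step 3
Reactants: 5 (4Z)-6-(tert-butyldimethylsilyloxy)-5-methylhex-4-enal; 6 but-3-en-2-one
Product: 7 (2R)-2-[(2Z)-4-(tert-butyldimethylsilyloxy)-3-methylbut-2-en-1-yl]-5-oxohexanal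
Conditions: (R)-2-[methoxy(diphenyl)methyl]pyrrolidine (5 mol%), ethyl 3,4-dihydroxybenzoate (20 mol%), neat, 4 °C
Reagents that add atoms: none
Why: Enamine-catalysed Michael addition of an aldehyde to a vinyl ketone; the E enamine is attacked on the face away from the methoxydiphenylmethyl group, which for the R catalyst should give the 2R aldehyde and so sets C2.

Step 4
Reactants: 7 (2R)-2-[(2Z)-4-(tert-butyldimethylsilyloxy)-3-methylbut-2-en-1-yl]-5-oxohexanal
Product: 8 (4R)-4-[(2Z)-4-(tert-butyldimethylsilyloxy)-3-methylbut-2-en-1-yl]cyclohex-2-en-1-one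
Conditions: LiOH, i-PrOH, rt
Reagents that add atoms: none
Why: Intramolecular aldol condensation of the methyl ketone onto the aldehyde (the only six-membered mode) and dehydration; mild hydroxide in 2-propanol should close the ring faster than the aldehyde α-centre epimerises, and that centre then becomes the less acidic γ-carbon of the enone.

Step 5
Reactants: 8 (4R)-4-[(2Z)-4-(tert-butyldimethylsilyloxy)-3-methylbut-2-en-1-yl]cyclohex-2-en-1-one
Product: 10 (4R)-4-[(2Z)-4-(tert-butyldimethylsilyloxy)-3-methylbut-2-en-1-yl]-3-[tris(methylsulfanyl)methyl]cyclohex-2-en-1-one, via lithium enolate 9 (not isolated)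
Conditions: HC(SMe)3, n-BuLi, THF, −78 °C; 8, −78 °C; then PhS(Cl)=N-t-Bu, THF, −78 °C
Reagents that add atoms: tris(methylsulfanyl)methane, CSC(SC)SC
Why: Conjugate addition of the sulfur-stabilised carboxyl anion equivalent (1,4-selective with cyclohexenones), then one-flask dehydrogenation of the regiodefined lithium enolate by the sulfinimidoyl chloride (S-attack at C12, syn-elimination with the C1 hydrogen); the C1 centre formed in passing is destroyed again, and C2 is untouched.

Step 6
Reactants: 10 (4R)-4-[(2Z)-4-(tert-butyldimethylsilyloxy)-3-methylbut-2-en-1-yl]-3-[tris(methylsulfanyl)methyl]cyclohex-2-en-1-one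
Product: 11 methyl (6R)-6-[(2Z)-4-(tert-butyldimethylsilyloxy)-3-methylbut-2-en-1-yl]-3-oxocyclohex-1-ene-1-carboxylate
Conditions: HgCl2, HgO, MeOH–H2O (12:1), rt
Reagents that add atoms: methanol, CO; water, O
Why: Thiophilic (divalent mercury) methanolysis of an orthothioester to the methyl ester; HgO takes up the acid released, so the silyl ether and the γ-stereocentre are not endangered, and HgCl2 is too weak an electrophile to attack the trisubstituted alkene.

Step 7
Reactants: 12 4-methyl-5,6-dihydro-2H-pyran-2-one
Product: 13 (2Z)-3-methylpent-2-ene-1,5-diol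
Conditions: i-Bu2AlH (4.5 equiv), CH2Cl2, −78 → 0 °C; KNaC4H4O6 (aq)
Reagents that add atoms: none
Why: Exhaustive 1,2-reduction of an unsaturated δ-lactone by i-Bu2AlH; the ring fixes the alkene geometry, so the diol is Z by construction.

Step 8
Reactants: 13 (2Z)-3-methylpent-2-ene-1,5-diol
Product: 14 (3Z)-5-chloro-3-methylpent-3-en-1-ol
Conditions: N-chlorosuccinimide, Me2S, CH2Cl2, −25 → 0 °C
Reagents that add atoms: N-chlorosuccinimide, O=C1CCC(=O)N1Cl
Why: Corey–Kim chlorination; the alkoxysulfonium salt of the allylic hydroxyl is displaced by chloride at the activated allylic carbon without rearrangement, while the saturated primary alcohol is not converted under these conditions.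

Step 9
Reactants: 14 (3Z)-5-chloro-3-methylpent-3-en-1-ol
Product: 15 (3Z)-5-chloro-3-methylpent-3-en-1-yl trifluoromethanesulfonate
Conditions: Tf2O, 2,6-lutidine, CH2Cl2, −78 °C; used at once
Reagents that add atoms: trifluoromethanesulfonic anhydride, O=S(=O)(OS(=O)(=O)C(F)(F)F)C(F)(F)F
Why: O-Sulfonylation of a primary alcohol with a hindered base at low temperature; the allylic chloride cannot cyclise onto the triflate as an ether oxygen could, so the reagent should last long enough to be used cold.

Step 10
Reactants: 11 methyl (6R)-6-[(2Z)-4-(tert-butyldimethylsilyloxy)-3-methylbut-2-en-1-yl]-3-oxocyclohex-1-ene-1-carboxylate; 16 5-bromo-2-methylpent-2-ene; 15 (3Z)-5-chloro-3-methylpent-3-en-1-yl trifluoromethanesulfonate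
Product: 20 methyl (1S,2R,6R)-6-[(2Z)-4-(tert-butyldimethylsilyloxy)-3-methylbut-2-en-1-yl]-2-[(3Z)-5-chloro-3-methylpent-3-en-1-yl]-1-(4-methylpent-3-en-1-yl)-3-oxocyclohexane-1-carboxylate, via Grignard reagent 17 (not isolated), via trimethylsilyl enol ether 18 (not isolated), via lithium enolate 19 (not isolated)
Conditions: 16, Mg, THF, rt; CuBr·SMe2 (10 mol%), Me3SiCl, HMPA, then 11, THF, −78 °C; volatiles removed, pentane, filtration under argon, evaporation; MeLi (1.0 equiv), THF, −20 → 0 °C; then 15, −78 → −30 °C; cold pH 7 buffer
Reagents that add atoms: none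
Why: A copper-catalysed (monovalent copper) Grignard conjugate addition accelerated by Me3SiCl is followed by regiospecific regeneration of the enolate from the silyl enol ether and SN2 alkylation; this is the established tandem conjugate addition and enolate trapping of cyclohexenones, which includes 3-alkoxycarbonyl enones that give quaternary β-carbons. The nucleophile enters β to the ketone at C1, not β to the ester, because only that mode gives the ketone enolate that Me3SiCl traps as 18, and the ester lowers the acceptor orbital enough to keep the fully substituted C1 reactive. No ring is closed in this step. At C1, allylic 1,2-strain with the ester holds the C2 arm pseudoaxial in 11 and the organocopper adds axially on the opposite face, so the side chain ends trans and the ester cis to C3. At C12, enolate 19 has the C2 arm and the side chain equatorial and the C1 ester axial; triflate 15 attacks axially, anti to that ester (the other face is blocked by it and would pass through a twist boat), which places C11 trans to the ester and trans to C3. This is the kinetic, axial epimer, so the reaction is quenched cold with buffer and the ketone is not exposed to base. Chemoselectivity rests on leaving-group ability: the primary triflate reacts at low temperature whereas the allylic chloride, the silyl ether and the neopentyl ester do not, and MeLi is limited to one equivalent at or below 0 °C so that Si–O cleavage outruns attack on the ester.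

Step 11
Reactants: 20 methyl (1S,2R,6R)-6-[(2Z)-4-(tert-butyldimethylsilyloxy)-3-methylbut-2-en-1-yl]-2-[(3Z)-5-chloro-3-methylpent-3-en-1-yl]-1-(4-methylpent-3-en-1-yl)-3-oxocyclohexane-1-carboxylate
Product: 21 methyl (1S,2R,6R)-2-[(3Z)-5-(benzenesulfonyl)-3-methylpent-3-en-1-yl]-6-[(2Z)-4-(tert-butyldimethylsilyloxy)-3-methylbut-2-en-1-yl]-1-(4-methylpent-3-en-1-yl)-3-oxocyclohexane-1-carboxylate
Conditions: PhSO2Na, Bu4NI (cat.), DMF, rt
Reagents that add atoms: sodium benzenesulfinate, [Na+].[O-]S(=O)c1ccccc1
Why: SN2 displacement of a primary allylic chloride by sulfinate at sulfur gives the allylic sulfone directly; the medium is essentially neutral, so C12 is not epimerised, and direct substitution keeps the Z alkene.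

Step 12
Reactants: 21 methyl (1S,2R,6R)-2-[(3Z)-5-(benzenesulfonyl)-3-methylpent-3-en-1-yl]-6-[(2Z)-4-(tert-butyldimethylsilyloxy)-3-methylbut-2-en-1-yl]-1-(4-methylpent-3-en-1-yl)-3-oxocyclohexane-1-carboxylate
Product: 22 methyl (6R,7S,8R)-6-[(3Z)-5-(benzenesulfonyl)-3-methylpent-3-en-1-yl]-8-[(2Z)-4-(tert-butyldimethylsilyloxy)-3-methylbut-2-en-1-yl]-7-(4-methylpent-3-en-1-yl)-1,4-dioxaspiro[4.5]decane-7-carboxylate
Conditions: Me3SiOCH2CH2OSiMe3, Me3SiOTf (cat.), CH2Cl2, −78 → −20 °C
Reagents that add atoms: 1,2-bis(trimethylsilyloxy)ethane, C[Si](C)(C)OCCO[Si](C)(C)C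
Why: Aprotic ketalisation with the bis-silyl ether of ethylene glycol under catalytic silyl triflate works on hindered ketones at low temperature, where enolisation toward C12 and loss of the silyl ether are not expected; it removes the enolisable ketone before any base is used.

Step 13
Reactants: 22 methyl (6R,7S,8R)-6-[(3Z)-5-(benzenesulfonyl)-3-methylpent-3-en-1-yl]-8-[(2Z)-4-(tert-butyldimethylsilyloxy)-3-methylbut-2-en-1-yl]-7-(4-methylpent-3-en-1-yl)-1,4-dioxaspiro[4.5]decane-7-carboxylate
Product: 23 methyl (6R,7S,8R)-6-[(3Z)-5-(benzenesulfonyl)-3-methylpent-3-en-1-yl]-8-[(2Z)-4-hydroxy-3-methylbut-2-en-1-yl]-7-(4-methylpent-3-en-1-yl)-1,4-dioxaspiro[4.5]decane-7-carboxylate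
Conditions: Bu4NF, THF, 0 °C
Reagents that add atoms: none
Why: Fluoride cleavage of a primary silyl ether; the ketal, the sulfone and the hindered ester are inert to fluoride.

Step 14
Reactants: 23 methyl (6R,7S,8R)-6-[(3Z)-5-(benzenesulfonyl)-3-methylpent-3-en-1-yl]-8-[(2Z)-4-hydroxy-3-methylbut-2-en-1-yl]-7-(4-methylpent-3-en-1-yl)-1,4-dioxaspiro[4.5]decane-7-carboxylate
Product: 24 methyl (6R,7S,8R)-6-[(3Z)-5-(benzenesulfonyl)-3-methylpent-3-en-1-yl]-8-[(2Z)-4-bromo-3-methylbut-2-en-1-yl]-7-(4-methylpent-3-en-1-yl)-1,4-dioxaspiro[4.5]decane-7-carboxylate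
Conditions: CBr4, PPh3, 2,6-lutidine, CH2Cl2, −20 → 0 °C
Reagents that add atoms: carbon tetrabromide, BrC(Br)(Br)Br
Why: Appel bromination of a primary allylic alcohol under neutral, buffered conditions; Z-allylic alcohols give Z-allylic bromides by direct displacement, and the ketal is not exposed to acid.

Step 15
Reactants: 24 methyl (6R,7S,8R)-6-[(3Z)-5-(benzenesulfonyl)-3-methylpent-3-en-1-yl]-8-[(2Z)-4-bromo-3-methylbut-2-en-1-yl]-7-(4-methylpent-3-en-1-yl)-1,4-dioxaspiro[4.5]decane-7-carboxylate
Product: 25 methyl (1S,2R,12R,4Z,8Z)-7-(benzenesulfonyl)-13,13-(ethylenedioxy)-5,9-dimethyl-1-(4-methylpent-3-en-1-yl)bicyclo[9.3.1]pentadeca-4,8-diene-1-carboxylate (labels of the first section; both C7 epimers)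
Conditions: KN(SiMe3)2, THF, −78 → −20 °C; 24 added slowly to a final 0.002 M
Reagents that add atoms: none
Why: Intramolecular SN2 alkylation of an allylic sulfone carbanion by a primary allylic bromide under high dilution, closing the twelve-membered ring by 12-exo-tet attack; sulfonyl-stabilised allyl anions alkylate at the α-carbon and keep their alkene geometry at low temperature, so both Z alkenes should survive, and the new C7 centre is of no consequence.

Step 16
Reactants: 25 methyl (1S,2R,12R,4Z,8Z)-7-(benzenesulfonyl)-13,13-(ethylenedioxy)-5,9-dimethyl-1-(4-methylpent-3-en-1-yl)bicyclo[9.3.1]pentadeca-4,8-diene-1-carboxylate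
Product: 26 (1S,2R,12R,4Z,8Z)-7-(benzenesulfonyl)-13,13-(ethylenedioxy)-5,9-dimethyl-1-(4-methylpent-3-en-1-yl)bicyclo[9.3.1]pentadeca-4,8-diene-1-carboxylic acid (both C7 epimers)
Conditions: n-PrSLi (from n-PrSH, n-BuLi), HMPA, rt; cold dilute HCl to pH 4
Reagents that add atoms: none
Why: SN2 dealkylation of a hindered methyl ester by thiolate at the O-methyl carbon, the only route open for a neopentyl ester whose carbonyl hydroxide cannot reach; it is placed here because thiolate would open the epoxide later and the carboxylate protects the carboxyl from hydride in step 17.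

Step 17
Reactants: 26 (1S,2R,12R,4Z,8Z)-7-(benzenesulfonyl)-13,13-(ethylenedioxy)-5,9-dimethyl-1-(4-methylpent-3-en-1-yl)bicyclo[9.3.1]pentadeca-4,8-diene-1-carboxylic acid
Product: 27 (1S,2R,12R,4Z,8Z)-13,13-(ethylenedioxy)-5,9-dimethyl-1-(4-methylpent-3-en-1-yl)bicyclo[9.3.1]pentadeca-4,8-diene-1-carboxylic acid
Conditions: PdCl2(dppp) (10 mol%), LiBHEt3, THF, 0 °C; cold dilute HCl to pH 4
Reagents that add atoms: none
Why: Palladium-catalysed reductive desulfonylation of an allylic sulfone; zerovalent palladium formed in situ ionises the C7–S bond and hydride is delivered to the less substituted allyl terminus C7, so the C8=C9 alkene should keep its place and geometry; the first equivalent of hydride only deprotonates the acid.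

Step 18
Reactants: 27 (1S,2R,12R,4Z,8Z)-13,13-(ethylenedioxy)-5,9-dimethyl-1-(4-methylpent-3-en-1-yl)bicyclo[9.3.1]pentadeca-4,8-diene-1-carboxylic acid
Product: 28 (1S,2R,12R,4Z,8Z)-5,9-dimethyl-1-(4-methylpent-3-en-1-yl)-13-oxobicyclo[9.3.1]pentadeca-4,8-diene-1-carboxylic acid
Conditions: pyridinium p-toluenesulfonate, acetone–H2O (10:1), 45 °C
Reagents that add atoms: water, O
Why: Acid-catalysed hydrolysis of a strained dioxolane under weakly acidic conditions that trisubstituted alkenes tolerate; short exposure limits acid-catalysed enolisation toward C12.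

Step 19
Reactants: 28 (1S,2R,12R,4Z,8Z)-5,9-dimethyl-1-(4-methylpent-3-en-1-yl)-13-oxobicyclo[9.3.1]pentadeca-4,8-diene-1-carboxylic acid
Product: 29 CNP0116395.1, the (1S,2R,12R,13S,4Z,8Z)-configured acid with a spiro-oxirane at C13
Conditions: Me3S+ I−, KN(SiMe3)2, THF, −10 °C; then 28, −10 °C → rt; cold aqueous KH2PO4
Reagents that add atoms: trimethylsulfonium iodide, C[S+](C)C.[I-]
Why: Corey–Chaykovsky epoxidation; dimethylsulfonium methylide adds irreversibly to the C13 carbonyl from the face anti to the adjacent C12–C11 bond and to the C1 side chain, and closure of the betaine then places the oxygen cis to C11 (13S); the acid is held as its carboxylate by an extra equivalent of base, and no alkene is touched.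

## Compound list

1 | 1-(tert-butyldimethylsilyloxy)propan-2-one | CC(=O)CO[Si](C)(C)C(C)(C)C | starting material
2 | (4-ethoxy-4-oxobutyl)triphenylphosphonium bromide | CCOC(=O)CCC[P+](c1ccccc1)(c1ccccc1)c1ccccc1.[Br-] | starting material
3 | ethyl 4-(triphenyl-λ5-phosphanylidene)butanoate (ylide, not isolated) | CCOC(=O)CCC=P(c1ccccc1)(c1ccccc1)c1ccccc1 | intermediate
4 | ethyl (4Z)-6-(tert-butyldimethylsilyloxy)-5-methylhex-4-enoate | CCOC(=O)CC/C=C(/C)CO[Si](C)(C)C(C)(C)C | intermediate
5 | (4Z)-6-(tert-butyldimethylsilyloxy)-5-methylhex-4-enal | O=CCC/C=C(/C)CO[Si](C)(C)C(C)(C)C | intermediate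
6 | but-3-en-2-one | CC(=O)C=C | starting material
7 | (2R)-2-[(2Z)-4-(tert-butyldimethylsilyloxy)-3-methylbut-2-en-1-yl]-5-oxohexanal | O=C[C@H](CCC(C)=O)C/C=C(/C)CO[Si](C)(C)C(C)(C)C | intermediate
8 | (4R)-4-[(2Z)-4-(tert-butyldimethylsilyloxy)-3-methylbut-2-en-1-yl]cyclohex-2-en-1-one | O=C1C=C[C@@H](C/C=C(/C)CO[Si](C)(C)C(C)(C)C)CC1 | intermediate
9 | lithium (4R)-4-[(2Z)-4-(tert-butyldimethylsilyloxy)-3-methylbut-2-en-1-yl]-3-[tris(methylsulfanyl)methyl]cyclohex-1-en-1-olate (C3 as formed, expected trans to the C4 chain; not isolated) | [Li+].[O-]C1=CC(C(SC)(SC)SC)[C@@H](C/C=C(/C)CO[Si](C)(C)C(C)(C)C)CC1 | intermediate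
10 | (4R)-4-[(2Z)-4-(tert-butyldimethylsilyloxy)-3-methylbut-2-en-1-yl]-3-[tris(methylsulfanyl)methyl]cyclohex-2-en-1-one | O=C1C=C(C(SC)(SC)SC)[C@@H](C/C=C(/C)CO[Si](C)(C)C(C)(C)C)CC1 | intermediate
11 | methyl (6R)-6-[(2Z)-4-(tert-butyldimethylsilyloxy)-3-methylbut-2-en-1-yl]-3-oxocyclohex-1-ene-1-carboxylate | COC(=O)C1=CC(=O)CC[C@@H]1C/C=C(/C)CO[Si](C)(C)C(C)(C)C | intermediate
12 | 4-methyl-5,6-dihydro-2H-pyran-2-one | CC1=CC(=O)OCC1 | starting material
13 | (2Z)-3-methylpent-2-ene-1,5-diol | OC/C=C(/C)CCO | intermediate
14 | (3Z)-5-chloro-3-methylpent-3-en-1-ol | OCC/C(C)=C\CCl | intermediate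
15 | (3Z)-5-chloro-3-methylpent-3-en-1-yl trifluoromethanesulfonate | ClC/C=C(/C)CCOS(=O)(=O)C(F)(F)F | intermediate
16 | 5-bromo-2-methylpent-2-ene | CC(C)=CCCBr | starting material
17 | (4-methylpent-3-en-1-yl)magnesium bromide (not isolated) | CC(C)=CCC[Mg]Br | intermediate
18 | methyl (1S,6R)-6-[(2Z)-4-(tert-butyldimethylsilyloxy)-3-methylbut-2-en-1-yl]-1-(4-methylpent-3-en-1-yl)-3-(trimethylsilyloxy)cyclohex-2-ene-1-carboxylate (not isolated) | CC(C)=CCC[C@]1(C(=O)OC)[C@@H](C/C=C(/C)CO[Si](C)(C)C(C)(C)C)CCC(O[Si](C)(C)C)=C1 | intermediate
19 | lithium (4R,5S)-4-[(2Z)-4-(tert-butyldimethylsilyloxy)-3-methylbut-2-en-1-yl]-5-(methoxycarbonyl)-5-(4-methylpent-3-en-1-yl)cyclohex-6-en-1-olate, the lithium enolate corresponding to 18 (not isolated) | [Li+].CC(C)=CCC[C@]1(C(=O)OC)[C@@H](C/C=C(/C)CO[Si](C)(C)C(C)(C)C)CCC([O-])=C1 | intermediate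
20 | methyl (1S,2R,6R)-6-[(2Z)-4-(tert-butyldimethylsilyloxy)-3-methylbut-2-en-1-yl]-2-[(3Z)-5-chloro-3-methylpent-3-en-1-yl]-1-(4-methylpent-3-en-1-yl)-3-oxocyclohexane-1-carboxylate | CC(C)=CCC[C@]1(C(=O)OC)[C@@H](C/C=C(/C)CO[Si](C)(C)C(C)(C)C)CCC(=O)[C@@H]1CC/C(C)=C\CCl | intermediate
21 | methyl (1S,2R,6R)-2-[(3Z)-5-(benzenesulfonyl)-3-methylpent-3-en-1-yl]-6-[(2Z)-4-(tert-butyldimethylsilyloxy)-3-methylbut-2-en-1-yl]-1-(4-methylpent-3-en-1-yl)-3-oxocyclohexane-1-carboxylate | CC(C)=CCC[C@]1(C(=O)OC)[C@@H](C/C=C(/C)CO[Si](C)(C)C(C)(C)C)CCC(=O)[C@@H]1CC/C(C)=C\CS(=O)(=O)c1ccccc1 | intermediate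
22 | methyl (6R,7S,8R)-6-[(3Z)-5-(benzenesulfonyl)-3-methylpent-3-en-1-yl]-8-[(2Z)-4-(tert-butyldimethylsilyloxy)-3-methylbut-2-en-1-yl]-7-(4-methylpent-3-en-1-yl)-1,4-dioxaspiro[4.5]decane-7-carboxylate | CC(C)=CCC[C@]1(C(=O)OC)[C@@H](C/C=C(/C)CO[Si](C)(C)C(C)(C)C)CCC2(OCCO2)[C@@H]1CC/C(C)=C\CS(=O)(=O)c1ccccc1 | intermediate
23 | methyl (6R,7S,8R)-6-[(3Z)-5-(benzenesulfonyl)-3-methylpent-3-en-1-yl]-8-[(2Z)-4-hydroxy-3-methylbut-2-en-1-yl]-7-(4-methylpent-3-en-1-yl)-1,4-dioxaspiro[4.5]decane-7-carboxylate | CC(C)=CCC[C@]1(C(=O)OC)[C@@H](C/C=C(/C)CO)CCC2(OCCO2)[C@@H]1CC/C(C)=C\CS(=O)(=O)c1ccccc1 | intermediate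
24 | methyl (6R,7S,8R)-6-[(3Z)-5-(benzenesulfonyl)-3-methylpent-3-en-1-yl]-8-[(2Z)-4-bromo-3-methylbut-2-en-1-yl]-7-(4-methylpent-3-en-1-yl)-1,4-dioxaspiro[4.5]decane-7-carboxylate | CC(C)=CCC[C@]1(C(=O)OC)[C@@H](C/C=C(/C)CBr)CCC2(OCCO2)[C@@H]1CC/C(C)=C\CS(=O)(=O)c1ccccc1 | intermediate
25 | methyl (1S,2R,12R,4Z,8Z)-7-(benzenesulfonyl)-13,13-(ethylenedioxy)-5,9-dimethyl-1-(4-methylpent-3-en-1-yl)bicyclo[9.3.1]pentadeca-4,8-diene-1-carboxylate (labels of the first section; both C7 epimers) | CC(C)=CCC[C@]1(C(=O)OC)[C@H]2C/C=C(/C)CC(S(=O)(=O)c3ccccc3)/C=C(/C)CC[C@H]1C1(OCCO1)CC2 | intermediate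
26 | the carboxylic acid corresponding to 25 (1S,2R,12R,4Z,8Z; both C7 epimers) | CC(C)=CCC[C@]1(C(=O)O)[C@H]2C/C=C(/C)CC(S(=O)(=O)c3ccccc3)/C=C(/C)CC[C@H]1C1(OCCO1)CC2 | intermediate
27 | (1S,2R,12R,4Z,8Z)-13,13-(ethylenedioxy)-5,9-dimethyl-1-(4-methylpent-3-en-1-yl)bicyclo[9.3.1]pentadeca-4,8-diene-1-carboxylic acid (labels of the first section) | CC(C)=CCC[C@]1(C(=O)O)[C@H]2C/C=C(/C)CC/C=C(/C)CC[C@H]1C1(OCCO1)CC2 | intermediate
28 | (1S,2R,12R,4Z,8Z)-5,9-dimethyl-1-(4-methylpent-3-en-1-yl)-13-oxobicyclo[9.3.1]pentadeca-4,8-diene-1-carboxylic acid (labels of the first section) | CC(C)=CCC[C@]1(C(=O)O)[C@H]2C/C=C(/C)CC/C=C(/C)CC[C@H]1C(=O)CC2 | intermediate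
29 | CNP0116395.1: (1S,2R,12R,13S,4Z,8Z)-5,9-dimethyl-1-(4-methylpent-3-en-1-yl)bicyclo[9.3.1]pentadeca-4,8-diene-1-carboxylic acid with a spiro-oxirane at C13, oxygen cis to C11 (labels of the first section) | CC(C)=CCC[C@]1(C(=O)O)[C@H]2C/C=C(/C)CC/C=C(/C)CC[C@H]1[C@@]1(CC2)CO1 | target

## Step count and least certain steps

Total step count: 19. Longest linear sequence: 16 steps (steps 1–6, 10 and 11–19, from 1 and 2); the triflate branch (steps 7–9) joins at step 10.

**Step 10 (key step).** Three processes could defeat it:
- Conjugate addition at the fully substituted C1 may be slowed by the neighbouring C2 arm, so that electron-transfer reduction of the doubly activated alkene, or attack β to the ester, competes.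
- Methyllithium may attack the ester before Si–O cleavage is complete.
- The hindered C12 enolate may be alkylated slowly, so that O-alkylation, elimination of the homoallylic triflate, or proton exchange leading to the equatorial C12 epimer takes over.

Fallback, from 11 and 16 back to 20: the silyl enol ether relay and methyllithium are given up. Bromide 16 and lithium metal in Et2O give (4-methylpent-3-en-1-yl)lithium F1. Two equivalents with CuI give the homocuprate lithium bis(4-methylpent-3-en-1-yl)cuprate F2, which adds to 11 at −78 °C without a silyl halide, so that lithium enolate 19 is formed directly. HMPA and triflate 15 are then added to the same flask, and 20 is reached without any reagent that can attack the ester.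

**Step 5.** The bulky, basic sulfur-stabilised anion may add to the carbonyl or remove the γ-hydrogen at C2 instead of adding at C1, and the one-flask dehydrogenation may be incomplete on a sulfur-rich enolate.

Fallback, from 8 back to 10: enolate 9 is intercepted with PhSeBr and the product is isolated as (4R)-4-[(2Z)-4-(tert-butyldimethylsilyloxy)-3-methylbut-2-en-1-yl]-2-(phenylselanyl)-3-[tris(methylsulfanyl)methyl]cyclohexan-1-one F3. Oxidation at selenium (H2O2, pyridine, CH2Cl2, 0 °C), which is much faster than oxidation of the thioether sulfurs, and syn-elimination of the selenoxide with the C1 hydrogen give 10.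

**Step 8.** The free homoallylic hydroxyl may cyclise onto the activated allylic position (the Z geometry favours a six-membered ether), or both hydroxyls may be chlorinated.

Fallback, from 13 back to 14: the cyclisation is used deliberately. Diol 13 is closed with p-toluenesulfonyl chloride and pyridine to 4-methyl-3,6-dihydro-2H-pyran F4, in which one C–O bond is allylic and the other is not. Acetyl chloride with catalytic ZnCl2 cleaves the allylic C–O bond to (3Z)-5-chloro-3-methylpent-3-en-1-yl acetate F5. i-Bu2AlH at −78 °C then removes the acetate without base and gives 14.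

**Step 17.** Hydride may be delivered to the tertiary terminus of the allylpalladium intermediate (moving the alkene to C7=C8), or the intermediate may equilibrate and lose the Z geometry.

Fallback, from 25 back to 27: the C–S bond is cleaved by electron transfer instead of through a π-allyl complex, and the order of the two unmasking steps is reversed. Na(Hg) with Na2HPO4 in MeOH–THF at −20 °C on ester 25 gives methyl (1S,2R,12R,4Z,8Z)-13,13-(ethylenedioxy)-5,9-dimethyl-1-(4-methylpent-3-en-1-yl)bicyclo[9.3.1]pentadeca-4,8-diene-1-carboxylate F6. n-PrSLi in HMPA then demethylates F6 to 27.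

**Step 19.** Four processes are of concern:
- The basic ylide may enolise the hindered ketone instead of adding.
- The carboxylate on the lower face may repel the ylide, so that facial selectivity erodes.
- C12 may epimerise through the enolate.
- The free acid may open the new epoxide during acidic isolation.

Fallback, from 28 back to 29: the acid is masked as an ester that fluoride removes. 2-(Trimethylsilyl)ethanol, PPh3 and diisopropyl azodicarboxylate alkylate the hindered carboxylate (Mitsunobu esterification with the acid as nucleophile) to the 2-(trimethylsilyl)ethyl ester of 28, F7. The ylide then meets a neutral ketone and should give the 2-(trimethylsilyl)ethyl ester of 29, F8. Bu4NF in THF releases the carboxylate by fragmentation at silicon, far from the epoxide, and work-up at pH 5 gives 29.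

## Further compounds

F1 | step 10 | (4-methylpent-3-en-1-yl)lithium | [Li]CCC=C(C)C
F2 | step 10 | lithium bis(4-methylpent-3-en-1-yl)cuprate | [Li+].CC(C)=CCC[Cu-]CCC=C(C)C
F3 | step 5 | (4R)-4-[(2Z)-4-(tert-butyldimethylsilyloxy)-3-methylbut-2-en-1-yl]-2-(phenylselanyl)-3-[tris(methylsulfanyl)methyl]cyclohexan-1-one (C2 and C3 as formed) | O=C1C([Se]c2ccccc2)C(C(SC)(SC)SC)[C@@H](C/C=C(/C)CO[Si](C)(C)C(C)(C)C)CC1
F4 | step 8 | 4-methyl-3,6-dihydro-2H-pyran | CC1=CCOCC1
F5 | step 8 | (3Z)-5-chloro-3-methylpent-3-en-1-yl acetate | CC(=O)OCC/C(C)=C\CCl
F6 | step 17 | methyl (1S,2R,12R,4Z,8Z)-13,13-(ethylenedioxy)-5,9-dimethyl-1-(4-methylpent-3-en-1-yl)bicyclo[9.3.1]pentadeca-4,8-diene-1-carboxylate (labels of the first section) | CC(C)=CCC[C@]1(C(=O)OC)[C@H]2C/C=C(/C)CC/C=C(/C)CC[C@H]1C1(OCCO1)CC2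
F7 | step 19 | 2-(trimethylsilyl)ethyl ester of keto acid 28 | CC(C)=CCC[C@]1(C(=O)OCC[Si](C)(C)C)[C@H]2C/C=C(/C)CC/C=C(/C)CC[C@H]1C(=O)CC2
F8 | step 19 | 2-(trimethylsilyl)ethyl ester of 29 | CC(C)=CCC[C@]1(C(=O)OCC[Si](C)(C)C)[C@H]2C/C=C(/C)CC/C=C(/C)CC[C@H]1[C@@]1(CC2)CO1
A1 | alternative 1 | (2Z,6Z,10E,14E)-geranylfarnesyl diphosphate | OP(=O)(O)OP(=O)(O)OC/C=C(/C)CC/C=C(/C)CC/C=C(\C)CC/C=C(\C)CCC=C(C)C
A2 | alternative 1 | bicyclo[9.3.1] hydrocarbon with C1 methyl and C13 exocyclic methylene | CC(C)=CCC[C@]1(C)[C@H]2C/C=C(/C)CC/C=C(/C)CC[C@H]1C(=C)CC2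
A3 | alternative 2 | bicyclo[9.3.1] methyl ester with C13 dioxolane and C7 benzenesulfonyl group (C7 epimers; same compound as 25) | CC(C)=CCC[C@]1(C(=O)OC)[C@H]2C/C=C(/C)CC(S(=O)(=O)c3ccccc3)/C=C(/C)CC[C@H]1C1(OCCO1)CC2
A4 | alternative 3 | twelve-membered-ring aldehyde: methyl ester with formyl on C2 and isopropenyl on C12 | CC(C)=CCC[C@]1(C(=O)OC)[C@H](C=O)C/C=C(/C)CC/C=C(/C)CC[C@H]1C(C)=C
A5 | alternative 3 | bicyclo[9.3.1] methyl ester with C13 exocyclic methylene and C15 hydroxyl | CC(C)=CCC[C@]1(C(=O)OC)[C@H]2C/C=C(/C)CC/C=C(/C)CC[C@H]1C(=C)C[C@H]2O
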